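**Plan**

1. Retrosynthetic cuts: C13 methylene and free 6-OH (from a masked α-formyl lactone plus formaldehyde), the C15–O ester bond, C4–C15 and C3–C4 (two couplings on a 1,1-dibromoalkene, the second cut being the ring closure), C1–C2, then the lactone bonds O–C8 and C11–C7 together, then C7=C8 (cross-metathesis).
2. Forward order: acyclic (E)-allylic alcohol 6 → rings B and A in one flask (step 7) → ten-membered ring (step 12) → C15 side chain → unmasking of the α-methylene lactone.
3. Enabling feature: O6–C6–C7–C11 are contiguous and the lactone bonds O–C8 and C11–C7 flank C7–C8, so ring A is the formal syn adduct of a carboxymethyl unit across an (E)-C7=C8 alkene.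
4. That unit is delivered from O6 through a one-carbon acetal tether (C13, temporary ring B), which is later excised as formate while formaldehyde supplies the exocyclic methylene.
5. Stereochemistry: C6 comes from (S)-but-3-ene-1,2-diol; C7 and C8 are relayed from C6 in step 7; C1=C10 from syn-carboalumination, C4=C5 from trans-selective coupling of the dibromoalkene, side-chain alkene from a Wittig reaction.

Key step: step 7

Assumption: germacrane numbering is used (ring C1–C10, lactone unit C11–C13, C14 methyl, C15 oxymethylene); the acetal carbon C13 (and C11 in 10) is carried as an epimer mixture, which is immaterial because C13 is excised and C11 becomes trigonal; pent-1-en-4-yne and (S)-but-3-ene-1,2-diol are taken as commercial.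

**Route**

Step 1
Reactants: 1 pent-1-en-4-yne
Product: 3 (E)-1-iodo-2-methylpenta-1,4-diene, via alkenylalane 2 (not isolated)
Conditions: AlMe3 (2.5 equiv), (C5H5)2ZrCl2 (0.25 equiv), CH2Cl2, 0 °C → rt; then I2, THF, –30 → 0 °C
Reagents that add atoms: trimethylaluminium C[Al](C)C; iodine II
Why: Zirconium-catalysed syn-carboalumination of the terminal alkyne (Negishi carboalumination) puts CH3 on C10 and aluminium on C1 cis to each other, the isolated alkene is left alone, and iodinolysis of the C–Al bond with retention fixes the (E)-C1=C10 geometry of the target.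

Step 2
Reactants: 4 (S)-but-3-ene-1,2-diol
Product: 5 (S)-1-[(tert-butyldimethylsilyl)oxy]but-3-en-2-ol
Conditions: TBSCl (1.05 equiv), imidazole, CH2Cl2, –10 → 0 °C
Reagents that add atoms: tert-butyldimethylsilyl chloride CC(C)(C)[Si](C)(C)Cl
Why: The primary hydroxyl is silylated much faster than the secondary allylic one (selective silyl ether formation), leaving the future C6 carbinol free; this stereocentre is bought in.

Step 3
Reactants: 3 (E)-1-iodo-2-methylpenta-1,4-diene (excess); 5 (S)-1-[(tert-butyldimethylsilyl)oxy]but-3-en-2-ol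
Product: 6 (2S,3E,6E)-1-[(tert-butyldimethylsilyl)oxy]-7-iodo-6-methylhepta-3,6-dien-2-ol
Conditions: second-generation Grubbs catalyst (5 mol%), 1,4-benzoquinone (10 mol%), CH2Cl2, 40 °C
Reagents that add atoms: none
Why: Olefin cross-metathesis between the monosubstituted alkene of 3 and the vinyl carbinol 5 should give the thermodynamically preferred (E)-C7=C8 alkene, the trisubstituted iodoalkene being inert to the ruthenium carbene and benzoquinone suppressing migration of the skipped diene.

Step 4
Reactants: 6 (2S,3E,6E)-1-[(tert-butyldimethylsilyl)oxy]-7-iodo-6-methylhepta-3,6-dien-2-ol; 7 methyl propiolate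
Product: 8 methyl (E)-3-{[(2S,3E,6E)-1-[(tert-butyldimethylsilyl)oxy]-7-iodo-6-methylhepta-3,6-dien-2-yl]oxy}prop-2-enoate
Conditions: PMe3 (10 mol%), CH2Cl2, 0 °C → rt
Reagents that add atoms: none
Why: Phosphine-catalysed oxa-Michael addition of the secondary alcohol to the propiolate gives the (E)-β-alkoxyacrylate, which attaches the future C11–C12–C13 unit to O6 without touching C6.

Step 5
Reactants: 8 methyl (E)-3-{[(2S,3E,6E)-1-[(tert-butyldimethylsilyl)oxy]-7-iodo-6-methylhepta-3,6-dien-2-yl]oxy}prop-2-enoate
Product: 9 (E)-3-{[(2S,3E,6E)-1-[(tert-butyldimethylsilyl)oxy]-7-iodo-6-methylhepta-3,6-dien-2-yl]oxy}prop-2-enoic acid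
Conditions: LiOH·H2O, THF/H2O, 0 °C → rt; then cold 1 M HCl to pH 3
Reagents that add atoms: lithium hydroxide [Li+].[OH-]
Why: Saponification of the vinylogous carbonate ester frees the carboxylic acid needed as the internal oxygen nucleophile, the silyl ether and iodoalkene being stable to cold aqueous hydroxide.

Step 6
Reactants: 9 (E)-3-{[(2S,3E,6E)-1-[(tert-butyldimethylsilyl)oxy]-7-iodo-6-methylhepta-3,6-dien-2-yl]oxy}prop-2-enoic acid
Product: 10 2-iodo-3-methoxy-3-{[(2S,3E,6E)-1-[(tert-butyldimethylsilyl)oxy]-7-iodo-6-methylhepta-3,6-dien-2-yl]oxy}propanoic acid (epimers at C2 and C3; used crude)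
Conditions: NIS (1.1 equiv), MeOH/CH2Cl2 (1:4), –40 → –10 °C, dark
Reagents that add atoms: N-iodosuccinimide O=C1CCC(=O)N1I; methanol CO
Why: Iodoalkoxylation of the enol ether (haloacetal formation as in the Ueno–Stork sequence) puts iodine on C11 and methanol on the oxocarbenium carbon C13, the enol ether being the most nucleophilic of the three alkenes, and the two new centres need no control.

Step 7
Reactants: 10 2-iodo-3-methoxy-3-{[(2S,3E,6E)-1-[(tert-butyldimethylsilyl)oxy]-7-iodo-6-methylhepta-3,6-dien-2-yl]oxy}propanoic acid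
Product: 12 (1R,4S,5R,6S)-6-{[(tert-butyldimethylsilyl)oxy]methyl}-4-[(E)-3-iodo-2-methylprop-2-en-1-yl]-8-methoxy-3,7-dioxabicyclo[3.3.0]octan-2-one (C8 epimers; bicyclo C1 = C11; C4 = C8; C5 = C7; C6 = C6; C8 = C13 in germacrane numbering), via cyclised iodo acid 11 (not isolated)
Conditions: Et3B (0.3 equiv, in portions), air, NaHCO3 (3 equiv), MeCN/H2O (1:1), 0.02 M, rt; then 50 °C
Reagents that add atoms: none
Why: Ethyl radicals from Et3B/O2 abstract iodine from the α-iodo carboxylate, the C11 radical adds 5-exo-trig to C7 of the (E)-C7=C8 bond through the O6–C13 acetal tether to close ring B, the C8 radical takes iodine from a second molecule of 10 to give 11, and the C11 carboxylate then displaces the C8 iodide 5-exo-tet with inversion to close lactone ring A, so that C11–C7 and O–C8 form in the one flask. The closest known reaction types are the Ueno–Stork haloacetal cyclisation run under iodine-atom-transfer conditions and the atom-transfer addition of α-iodo acids to alkenes with in situ lactonisation. C7 is set by C6, because in the chair-like 5-exo transition state the CH2OTBS group on C6 sits pseudo-equatorial, which places C5 and C8 trans on ring B. C8 is set by C7 and C11, because iodine should be delivered to the C8 radical (C9 eclipsing H7) on the face remote from the carboxylate-bearing C11 and the SN2 inversion then places C9 on the convex face of the cis-fused bicycle, trans to C6 across ring A, an outcome that corresponds to formal syn addition of C11 and O to the (E)-alkene; C11 is fixed by the obligatory cis ring fusion and C13 remains an irrelevant epimer mixture. The step needs 5-exo rather than 6-endo closure, attack on C7=C8 rather than on the iodoalkene, and a carboxylate cis to C8; the four-atom tether, the unreactive trisubstituted iodoalkene and the pseudo-equatorial preference of the carboxylate on the radical carbon should secure these, and any iodo acid with the carboxylate trans to C8 stays in the aqueous phase on extraction of the neutral lactone.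

Step 8
Reactants: 12 (1R,4S,5R,6S)-6-{[(tert-butyldimethylsilyl)oxy]methyl}-4-[(E)-3-iodo-2-methylprop-2-en-1-yl]-8-methoxy-3,7-dioxabicyclo[3.3.0]octan-2-one
Product: 13 (1R,4S,5R,6S)-6-{[(tert-butyldimethylsilyl)oxy]methyl}-8-methoxy-4-[(E)-2-methylpenta-2,4-dien-1-yl]-3,7-dioxabicyclo[3.3.0]octan-2-one
Conditions: tributyl(vinyl)stannane (1.5 equiv), Pd(PPh3)4 (5 mol%), CuI (10 mol%), DMF, rt → 40 °C
Reagents that add atoms: tributyl(vinyl)stannane C=C[Sn](CCCC)(CCCC)CCCC
Why: Stille coupling of the alkenyl iodide with the vinylstannane under neutral conditions proceeds with retention at C1 and installs C2–C3 as the terminal vinyl group of an (E)-diene, the lactone and acetal being untouched.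

Step 9
Reactants: 13 (1R,4S,5R,6S)-6-{[(tert-butyldimethylsilyl)oxy]methyl}-8-methoxy-4-[(E)-2-methylpenta-2,4-dien-1-yl]-3,7-dioxabicyclo[3.3.0]octan-2-one
Product: 14 (1R,4S,5R,6S)-6-(hydroxymethyl)-8-methoxy-4-[(E)-2-methylpenta-2,4-dien-1-yl]-3,7-dioxabicyclo[3.3.0]octan-2-one
Conditions: HF·pyridine, pyridine, THF, 0 °C → rt
Reagents that add atoms: none
Why: Buffered fluoride cleaves the primary silyl ether to free the C5 hydroxyl while the methyl acetal and the lactone survive.

Step 10
Reactants: 14 (1R,4S,5R,6S)-6-(hydroxymethyl)-8-methoxy-4-[(E)-2-methylpenta-2,4-dien-1-yl]-3,7-dioxabicyclo[3.3.0]octan-2-one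
Product: 15 (1R,4S,5R,6S)-6-formyl-8-methoxy-4-[(E)-2-methylpenta-2,4-dien-1-yl]-3,7-dioxabicyclo[3.3.0]octan-2-one (used at once)
Conditions: Dess–Martin periodinane, pyridine, CH2Cl2, 0 °C → rt
Reagents that add atoms: none
Why: Dess–Martin oxidation gives the α-alkoxy aldehyde under buffered, non-epimerising conditions so that C6 is preserved.

Step 11
Reactants: 15 (1R,4S,5R,6S)-6-formyl-8-methoxy-4-[(E)-2-methylpenta-2,4-dien-1-yl]-3,7-dioxabicyclo[3.3.0]octan-2-one
Product: 16 (1R,4S,5R,6S)-6-(2,2-dibromoethenyl)-8-methoxy-4-[(E)-2-methylpenta-2,4-dien-1-yl]-3,7-dioxabicyclo[3.3.0]octan-2-one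
Conditions: CBr4, PPh3, Et3N, CH2Cl2, 0 °C
Reagents that add atoms: carbon tetrabromide BrC(Br)(Br)Br
Why: Ramirez dibromo-olefination (first stage of the Corey–Fuchs sequence) converts the aldehyde into the 1,1-dibromoalkene C5=C4Br2, after which C6 is no longer epimerisable.

Step 12
Reactants: 16 (1R,4S,5R,6S)-6-(2,2-dibromoethenyl)-8-methoxy-4-[(E)-2-methylpenta-2,4-dien-1-yl]-3,7-dioxabicyclo[3.3.0]octan-2-one
Product: 18 tricyclic bromide: (1(10)E,4Z)-4-bromocyclodeca-1(10),4-diene ring (C14 methyl on C10) trans-fused at C7–C8 to lactone ring A and at C6–C7 to the 13-methoxytetrahydrofuran ring B; stereocentres as in 12, via alkylborane 17 (not isolated)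
Conditions: 9-BBN-H (1.3 equiv), THF, 0 °C → rt; then slow addition to PdCl2(dppf) (15 mol%), AsPh3 (30 mol%), aqueous K3PO4, DMF/THF, 50 °C, final 0.002 M; work-up at pH 5
Reagents that add atoms: none
Why: 9-BBN hydroborates only the terminal vinyl group of the diene to put boron on C3, and intramolecular B-alkyl Suzuki–Miyaura coupling then takes place at the more reactive C–Br bond trans to C6 of the 1,1-dibromoalkene, closing the ten-membered ring with C3 trans to C6 and leaving the bromine cis to C6 for the next coupling.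

Step 13
Reactants: 18 tricyclic bromide
Product: 19 tricyclic allylic alcohol: the 4-(hydroxymethyl) analogue of 18 ((1(10)E,4Z); C15–OH on C4, cis to C6)
Conditions: (tributylstannyl)methanol (2 equiv), Pd(PtBu3)2 (10 mol%), CsF, 1,4-dioxane, 50 °C
Reagents that add atoms: (tributylstannyl)methanol OC[Sn](CCCC)(CCCC)CCCC
Why: Stille coupling of the remaining alkenyl bromide with (tributylstannyl)methanol introduces C15 as a hydroxymethyl group with retention, giving the C4=C5 geometry of the target at a temperature that should not trigger Cope rearrangement of the 1,5-diene.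

Step 14
Reactants: 20 (tert-butyldimethylsilyloxy)acetaldehyde; 21 ethyl 2-(triphenylphosphoranylidene)propanoate
Product: 22 ethyl (E)-4-[(tert-butyldimethylsilyl)oxy]-2-methylbut-2-enoate
Conditions: CH2Cl2, rt
Reagents that add atoms: none
Why: Wittig olefination with the stabilised α-methyl ylide gives the (E)-trisubstituted enoate of the side chain.

Step 15
Reactants: 22 ethyl (E)-4-[(tert-butyldimethylsilyl)oxy]-2-methylbut-2-enoate
Product: 23 (E)-4-[(tert-butyldimethylsilyl)oxy]-2-methylbut-2-enoic acid
Conditions: LiOH·H2O, THF/MeOH/H2O, 0 °C → rt; then 1 M HCl to pH 4 at 0 °C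
Reagents that add atoms: lithium hydroxide [Li+].[OH-]
Why: Mild saponification of the ethyl ester gives the acid without loss of the primary silyl ether.

Step 16
Reactants: 19 tricyclic allylic alcohol; 23 (E)-4-[(tert-butyldimethylsilyl)oxy]-2-methylbut-2-enoic acid
Product: 24 tricyclic ester: the 15-O-[(E)-4-(tert-butyldimethylsilyloxy)-2-methylbut-2-enoyl] derivative of 19
Conditions: DCC, DMAP (10 mol%), CH2Cl2, 0 °C → rt
Reagents that add atoms: none
Why: Steglich esterification acylates the only free hydroxyl (primary allylic C15–OH) while O6 is still locked in ring B, so no selectivity between hydroxyls is required.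

Step 17
Reactants: 24 tricyclic ester
Product: 25 lactol: the 13-hydroxy (hemiacetal) analogue of 24 with the side-chain hydroxyl free (C13 epimers; masked 6-hydroxy-α-formyl lactone)
Conditions: AcOH/THF/H2O (3:1:1), 40 °C
Reagents that add atoms: water O
Why: Mild aqueous acid hydrolyses the five-membered methyl acetal to the lactol and at the same time removes the primary silyl ether, conditions under which the lactone and the allylic ester are stable.

Step 18
Reactants: 25 lactol
Product: 26 CNP0326626.1
Conditions: paraformaldehyde (excess), K2CO3, THF, rt → 40 °C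
Reagents that add atoms: formaldehyde C=O
Why: Under carbonate the lactol opens to the enolate of the α-formyl lactone with O6 released, aldol addition to formaldehyde at C11 is followed by C-to-O formyl transfer and E1cB loss of formate (deformylative α-methylenation), which creates C11=C13 and leaves the lactone on O8 because only the formyl group can be transferred.

**Compound list**

1 | pent-1-en-4-yne | C#CCC=C | starting material
2 | (E)-dimethyl(2-methylpenta-1,4-dien-1-yl)alane | C=CC/C(C)=C/[Al](C)C | intermediate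
3 | (E)-1-iodo-2-methylpenta-1,4-diene | C=CC/C(C)=C/I | intermediate
4 | (S)-but-3-ene-1,2-diol | OC[C@@H](O)C=C | starting material
5 | (S)-1-[(tert-butyldimethylsilyl)oxy]but-3-en-2-ol | CC(C)(C)[Si](C)(C)OC[C@@H](O)C=C | intermediate
6 | (2S,3E,6E)-1-[(tert-butyldimethylsilyl)oxy]-7-iodo-6-methylhepta-3,6-dien-2-ol | CC(C)(C)[Si](C)(C)OC[C@@H](O)/C=C/C/C(C)=C/I | intermediate
7 | methyl propiolate | C#CC(=O)OC | starting material
8 | methyl (E)-3-{[(2S,3E,6E)-1-[(tert-butyldimethylsilyl)oxy]-7-iodo-6-methylhepta-3,6-dien-2-yl]oxy}prop-2-enoate | COC(=O)/C=C/O[C@H](CO[Si](C)(C)C(C)(C)C)/C=C/C/C(C)=C/I | intermediate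
9 | (E)-3-{[(2S,3E,6E)-1-[(tert-butyldimethylsilyl)oxy]-7-iodo-6-methylhepta-3,6-dien-2-yl]oxy}prop-2-enoic acid | OC(=O)/C=C/O[C@H](CO[Si](C)(C)C(C)(C)C)/C=C/C/C(C)=C/I | intermediate
10 | 2-iodo-3-methoxy-3-{[(2S,3E,6E)-1-[(tert-butyldimethylsilyl)oxy]-7-iodo-6-methylhepta-3,6-dien-2-yl]oxy}propanoic acid (epimers at C2 and C3) | OC(=O)C(I)C(OC)O[C@H](CO[Si](C)(C)C(C)(C)C)/C=C/C/C(C)=C/I | intermediate
11 | cyclised iodo acid: (5S)-5-{[(tert-butyldimethylsilyl)oxy]methyl}-4-[(3E)-1,4-diiodo-3-methylbut-3-en-1-yl]-2-methoxyoxolane-3-carboxylic acid (3,4-cis; 4,5-trans; C2 epimers) | OC(=O)[C@H]1C(OC)O[C@H](CO[Si](C)(C)C(C)(C)C)[C@H]1[C@H](I)C/C(C)=C/I | intermediate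
12 | (1R,4S,5R,6S)-6-{[(tert-butyldimethylsilyl)oxy]methyl}-4-[(E)-3-iodo-2-methylprop-2-en-1-yl]-8-methoxy-3,7-dioxabicyclo[3.3.0]octan-2-one (C8 epimers) | COC1O[C@H](CO[Si](C)(C)C(C)(C)C)[C@H]2[C@H](C/C(C)=C/I)OC(=O)[C@@H]12 | intermediate
13 | (1R,4S,5R,6S)-6-{[(tert-butyldimethylsilyl)oxy]methyl}-8-methoxy-4-[(E)-2-methylpenta-2,4-dien-1-yl]-3,7-dioxabicyclo[3.3.0]octan-2-one | COC1O[C@H](CO[Si](C)(C)C(C)(C)C)[C@H]2[C@H](C/C(C)=C/C=C)OC(=O)[C@@H]12 | intermediate
14 | (1R,4S,5R,6S)-6-(hydroxymethyl)-8-methoxy-4-[(E)-2-methylpenta-2,4-dien-1-yl]-3,7-dioxabicyclo[3.3.0]octan-2-one | COC1O[C@H](CO)[C@H]2[C@H](C/C(C)=C/C=C)OC(=O)[C@@H]12 | intermediate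
15 | (1R,4S,5R,6S)-6-formyl-8-methoxy-4-[(E)-2-methylpenta-2,4-dien-1-yl]-3,7-dioxabicyclo[3.3.0]octan-2-one | COC1O[C@H](C=O)[C@H]2[C@H](C/C(C)=C/C=C)OC(=O)[C@@H]12 | intermediate
16 | (1R,4S,5R,6S)-6-(2,2-dibromoethenyl)-8-methoxy-4-[(E)-2-methylpenta-2,4-dien-1-yl]-3,7-dioxabicyclo[3.3.0]octan-2-one | COC1O[C@H](C=C(Br)Br)[C@H]2[C@H](C/C(C)=C/C=C)OC(=O)[C@@H]12 | intermediate
17 | alkylborane: 4-[(E)-5-(9-borabicyclo[3.3.1]nonan-9-yl)-2-methylpent-2-en-1-yl] analogue of 16 | COC1O[C@H](C=C(Br)Br)[C@H]2[C@H](C/C(C)=C/CCB3C4CCCC3CCC4)OC(=O)[C@@H]12 | intermediate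
18 | tricyclic bromide: (1(10)E,4Z)-4-bromocyclodeca-1(10),4-diene ring trans-fused at C7–C8 to lactone ring A and at C6–C7 to 13-methoxytetrahydrofuran ring B; rings A and B cis-fused at C7–C11 | COC1O[C@@H]2/C=C(\Br)CC/C=C(\C)C[C@@H]3OC(=O)[C@@H]1[C@@H]23 | intermediate
19 | tricyclic allylic alcohol: 4-(hydroxymethyl) analogue of 18 | COC1O[C@@H]2/C=C(\CO)CC/C=C(\C)C[C@@H]3OC(=O)[C@@H]1[C@@H]23 | intermediate
20 | (tert-butyldimethylsilyloxy)acetaldehyde | O=CCO[Si](C)(C)C(C)(C)C | starting material
21 | ethyl 2-(triphenylphosphoranylidene)propanoate | CCOC(=O)C(C)=P(c1ccccc1)(c1ccccc1)c1ccccc1 | starting material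
22 | ethyl (E)-4-[(tert-butyldimethylsilyl)oxy]-2-methylbut-2-enoate | CCOC(=O)/C(C)=C/CO[Si](C)(C)C(C)(C)C | intermediate
23 | (E)-4-[(tert-butyldimethylsilyl)oxy]-2-methylbut-2-enoic acid | OC(=O)/C(C)=C/CO[Si](C)(C)C(C)(C)C | intermediate
24 | tricyclic ester: 15-O-[(E)-4-(tert-butyldimethylsilyloxy)-2-methylbut-2-enoyl] derivative of 19 | COC1O[C@@H]2/C=C(\COC(=O)/C(C)=C/CO[Si](C)(C)C(C)(C)C)CC/C=C(\C)C[C@@H]3OC(=O)[C@@H]1[C@@H]23 | intermediate
25 | lactol: 13-hydroxy analogue of 24 with free side-chain hydroxyl (C13 epimers) | OC1O[C@@H]2/C=C(\COC(=O)/C(C)=C/CO)CC/C=C(\C)C[C@@H]3OC(=O)[C@@H]1[C@@H]23 | intermediate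
26 | CNP0326626.1: (1(10)E,4Z)-6-hydroxy-15-[(E)-4-hydroxy-2-methylbut-2-enoyloxy]germacra-1(10),4,11(13)-trien-12,8-olide, (6R,7S,8S) | C=C1C(=O)O[C@H]2C/C(C)=C/CC/C(COC(=O)/C(C)=C/CO)=C/[C@@H](O)[C@H]12 | target

**Step count and risks**

Total step count: 18. Longest linear sequence: 15 steps (steps 1, 3–13, 16–18).

Three steps most likely to fail:

Step 12 (ring closure). Intermolecular coupling and protodeboronation may outrun a closure that has to build a strained (E,E)-cyclodeca-1,5-diene, and discrimination between the two C–Br bonds may erode if the trans pathway is slow. The fallback sets out from 16 and returns at 18. The borane 17 is made as before but oxidised (NaBO3·4H2O) to the homoallylic primary alcohol F1. Appel iodination (I2, PPh3, imidazole) gives the primary iodide F2. Zinc insertion (Zn dust, LiCl, THF) gives the alkylzinc iodide F3, which is not isolated. It is cyclised under anhydrous, base-free conditions by intramolecular Negishi coupling (PdCl2(DPEphos), THF, high dilution); this reaction type is selective for the bromine trans to the substituent of 1,1-dibromoalkenes.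

Step 7 (key step). The radical chain may deliver the C11 epimer whose carboxylate is trans to C8 and cannot lactonise, the C8 iodide may be reduced or eliminated before displacement, or the mixed acetal may be lost in the aqueous medium. The fallback sets out from 8 (skipping step 5) and returns at 12. It separates the radical and ionic events. Iodomethoxylation of 8 (NIS, MeOH) gives the methyl iodoacetal ester F4. Anhydrous iodine-atom-transfer cyclisation (Et3B, air, benzene) gives the γ-iodo ester F5, which is isolated and freed from its C11 epimer. Silver-assisted closure (AgOTf, 2,6-di-tert-butylpyridine, CH2Cl2) through participation of the ester carbonyl, with inversion at C8 and loss of the methyl group, then gives 12.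

Step 17 (acid unmasking). Hydrolysis of the β-carbonyl-deactivated acetal may be slow enough that acid-promoted transannular cyclisation of the 1(10),4-diene or ionisation of the allylic C15 ester competes. The fallback sets out from 24 and returns at 25. The acetal is cleaved with Me2BBr (CH2Cl2, –78 °C, then aqueous NaHCO3) to the silyl-protected lactol F6, and the silyl ether is then removed with buffered HF·pyridine.

**Further compounds**

F1 | step 12 | (1R,4S,5R,6S)-6-(2,2-dibromoethenyl)-4-[(E)-5-hydroxy-2-methylpent-2-en-1-yl]-8-methoxy-3,7-dioxabicyclo[3.3.0]octan-2-one | COC1O[C@H](C=C(Br)Br)[C@H]2[C@H](C/C(C)=C/CCO)OC(=O)[C@@H]12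
F2 | step 12 | (1R,4S,5R,6S)-6-(2,2-dibromoethenyl)-4-[(E)-5-iodo-2-methylpent-2-en-1-yl]-8-methoxy-3,7-dioxabicyclo[3.3.0]octan-2-one | COC1O[C@H](C=C(Br)Br)[C@H]2[C@H](C/C(C)=C/CCI)OC(=O)[C@@H]12
F3 | step 12 | alkylzinc iodide derived from F2 (zinc on C3) | COC1O[C@H](C=C(Br)Br)[C@H]2[C@H](C/C(C)=C/CC[Zn]I)OC(=O)[C@@H]12
F4 | step 7 | methyl 2-iodo-3-methoxy-3-{[(2S,3E,6E)-1-[(tert-butyldimethylsilyl)oxy]-7-iodo-6-methylhepta-3,6-dien-2-yl]oxy}propanoate | COC(=O)C(I)C(OC)O[C@H](CO[Si](C)(C)C(C)(C)C)/C=C/C/C(C)=C/I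
F5 | step 7 | methyl (5S)-5-{[(tert-butyldimethylsilyl)oxy]methyl}-4-[(3E)-1,4-diiodo-3-methylbut-3-en-1-yl]-2-methoxyoxolane-3-carboxylate (3,4-cis; 4,5-trans) | COC(=O)[C@H]1C(OC)O[C@H](CO[Si](C)(C)C(C)(C)C)[C@H]1[C@H](I)C/C(C)=C/I
F6 | step 17 | silyl-protected lactol: 13-hydroxy analogue of 24 | OC1O[C@@H]2/C=C(\COC(=O)/C(C)=C/CO[Si](C)(C)C(C)(C)C)CC/C=C(\C)C[C@@H]3OC(=O)[C@@H]1[C@@H]23
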